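**Assumption:** 5-acetyl-2-hydroxybenzaldehyde (1) is bought as a catalogue compound; the ligand hand written in step 2 is confirmed on first use (its mirror image is equally available).

## Retrosynthetic overview

1. Ester C–O bond: 11 ⇒ alcohol 5 + CO + (Z)-vinyl iodide 9 (palladium alkoxycarbonylation; the alkene geometry is carried over from 9, made from crotonaldehyde 6 in three steps).
2. Key C–C bond, C2–C3 of 5 ⇒ aldehyde ether 3: the oxygen-bearing allylic carbon (future C2) is made a carbanion equivalent (γ-aryloxyallylchromium from the allylic C–H) and adds to the ortho CHO carbon. Two carbons that are both natural electrophiles are joined, giving the 1,2-dioxygenated unit and both stereocentres in one step.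
3. 3 ⇒ 5-acetylsalicylaldehyde 1 + methallyl chloride 2 (Williamson ether synthesis).
4. Rings: the benzene ring is bought with 1; the dihydrofuran ring is the only ring made, closed in the key step.

## Route

Step 1
Reactants: 1 5-acetyl-2-hydroxybenzaldehyde; 2 3-chloro-2-methylprop-1-ene
Product: 3 5-acetyl-2-[(2-methylprop-2-en-1-yl)oxy]benzaldehyde
Conditions: K2CO3, KI (cat.), DMF, 60 °C
Reagents that add atoms: none
Why: Williamson O-alkylation (SN2) of the acidic phenoxide on the allylic chloride with iodide catalysis, under which the aldehyde and the ketone are inert.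

Step 2
Reactants: 3 5-acetyl-2-[(2-methylprop-2-en-1-yl)oxy]benzaldehyde
Product: 5 1-[(2R,3S)-3-hydroxy-2-(prop-1-en-2-yl)-2,3-dihydro-1-benzofuran-5-yl]ethan-1-one, via allylchromium dichloride 4 (not isolated)
Conditions: CrCl2 (10 mol%), (S,R)-cyclopropylidene-bridged indane-bis(oxazoline) ligand (11 mol%), 9-mesityl-10-methylacridinium perchlorate (5 mol%), thiophosphoric imide HAT co-catalyst (10 mol%), Mg(ClO4)2 (1 equiv), CH2Cl2 (0.02 M), 430 nm LED, rt
Reagents that add atoms: none
Why: Proposed new method: the sulfur radical formed by photo-oxidation of the HAT co-catalyst abstracts the weakest, hydridic C–H of 3 (the OCH2, which is both allylic and α to oxygen), divalent chromium traps the resulting 1-aryloxy-2-methylallyl radical at its CH2 end to give allylchromium 4, and 4 adds through its oxygen-bearing γ-carbon to the ortho aldehyde in a chair Zimmerman–Traxler transition state fused to the forming five-membered ring (E enol ether, aryloxy and aldehyde aryl both equatorial, hence trans C2/C3), while the bis(oxazoline) on chromium selects Re-face attack on the aldehyde (3S, and with it 2R) and the reduced acridine returns trivalent chromium to the divalent state, so that the step is a redox-neutral isomerisation with no by-product; the closest known reactions are the acridinium/thiol/CrCl2–bis(oxazoline) asymmetric allylation of aldehydes through allylic C–H abstraction of simple alkenes (intermolecular, anti-selective, Nozaki–Hiyama–Kishi type) and the anti-selective addition of γ-alkoxyallylchromium reagents to aldehydes.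

Step 3
Reactants: 6 (E)-but-2-enal
Product: 7 (Z)-2-iodobut-2-enal
Conditions: I2, K2CO3, DMAP (cat.), THF/H2O (1:1), rt
Reagents that add atoms: iodine, II
Why: Baylis–Hillman-type α-iodination of an enal (DMAP-mediated addition–iodination–elimination), which gives the thermodynamically preferred (Z)-isomer with iodine cis to the methyl group.

Step 4
Reactants: 7 (Z)-2-iodobut-2-enal
Product: 8 (Z)-2-iodobut-2-en-1-ol
Conditions: NaBH4, MeOH, 0 °C
Reagents that add atoms: none
Why: Chemoselective 1,2-reduction of the aldehyde by borohydride, which leaves the C–I bond and the alkene geometry untouched.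

Step 5
Reactants: 8 (Z)-2-iodobut-2-en-1-ol
Product: 9 (Z)-2-iodobut-2-en-1-yl acetate
Conditions: Ac2O, Et3N, DMAP (cat.), CH2Cl2, 0 °C to rt
Reagents that add atoms: acetic anhydride, CC(=O)OC(C)=O
Why: DMAP-catalysed O-acetylation of the primary allylic alcohol, which installs the side-chain acetate before the carbonylation so that the hydroxyl cannot close onto the acylpalladium to a β-lactone.

Step 6
Reactants: 5 1-[(2R,3S)-3-hydroxy-2-(prop-1-en-2-yl)-2,3-dihydro-1-benzofuran-5-yl]ethan-1-one; 9 (Z)-2-iodobut-2-en-1-yl acetate
Product: 11 (2R,3S)-5-acetyl-2-(prop-1-en-2-yl)-2,3-dihydro-1-benzofuran-3-yl (2Z)-2-[(acetyloxy)methyl]but-2-enoate, via acylpalladium iodide 10 (not isolated)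
Conditions: 9 (1.5 equiv), Pd(OAc)2 (5 mol%), Xantphos (6 mol%), CO (1 atm), iPr2NEt (2 equiv), toluene, 50 °C
Reagents that add atoms: carbon monoxide, [C-]#[O+]
Why: Palladium-catalysed alkoxycarbonylation of a vinyl iodide (Heck carbonylation), in which zerovalent palladium inserts into the C–I bond of 9 with retention, CO insertion gives acylpalladium 10 and the C3–OH of 5 attacks it, so that the (Z)-geometry comes from 9, no activated angelate-type acid that could isomerise is handled, and neither stereocentre of 5 is touched.

## Compound list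

1 | 5-acetyl-2-hydroxybenzaldehyde | CC(=O)c1ccc(O)c(C=O)c1 | starting material
2 | 3-chloro-2-methylprop-1-ene (methallyl chloride) | C=C(C)CCl | starting material
3 | 5-acetyl-2-[(2-methylprop-2-en-1-yl)oxy]benzaldehyde | CC(=O)c1ccc(OCC(C)=C)c(C=O)c1 | intermediate
4 | [(2E)-3-(4-acetyl-2-formylphenoxy)-2-methylprop-2-en-1-yl]chromium dichloride (not isolated; bis(oxazoline) ligand not drawn) | CC(=O)c1ccc(O/C=C(\C)C[Cr](Cl)Cl)c(C=O)c1 | intermediate
5 | 1-[(2R,3S)-3-hydroxy-2-(prop-1-en-2-yl)-2,3-dihydro-1-benzofuran-5-yl]ethan-1-one (trans) | C=C(C)[C@H]1Oc2ccc(C(C)=O)cc2[C@@H]1O | intermediate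
6 | (E)-but-2-enal (crotonaldehyde) | C/C=C/C=O | starting material
7 | (Z)-2-iodobut-2-enal | C/C=C(\I)C=O | intermediate
8 | (Z)-2-iodobut-2-en-1-ol | C/C=C(\I)CO | intermediate
9 | (Z)-2-iodobut-2-en-1-yl acetate | C/C=C(\I)COC(C)=O | intermediate
10 | {(2Z)-2-[(acetyloxy)methyl]but-2-enoyl}palladium iodide (not isolated; phosphine not drawn) | C/C=C(/COC(C)=O)C(=O)[Pd]I | intermediate
11 | (2R,3S)-5-acetyl-2-(prop-1-en-2-yl)-2,3-dihydro-1-benzofuran-3-yl (2Z)-2-[(acetyloxy)methyl]but-2-enoate | C=C(C)[C@H]1Oc2ccc(C(C)=O)cc2[C@@H]1OC(=O)/C(=C\C)COC(C)=O | target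

## Step count and risks

Total steps: 6. Longest linear sequence: 4 steps (6 → 7 → 8 → 9 → 11); the benzofuran branch is 3 steps (1 → 3 → 5 → 11).

**Most likely to fail, first: step 2.** The intramolecular, asymmetric version of the C–H allylation is untested. Hydrogen abstraction could also occur at the vinylic methyl group (leading to a seven-membered ring) or at the aldehyde C–H, and the trans/cis ratio and the ee in a ring-forming transition state are not known. Reversible hydrogen abstraction at C2 of the product can only move cis material towards the more stable trans isomer and does not touch C3.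

The fallback sets out from 1 and comes back at 5. It makes the same C2–C3 bond with a chiral sulfonium allylide. (2R,5R)-2,5-Dimethylthiolane is alkylated with 3-bromo-2-methylprop-1-ene (acetone, rt) to (2R,5R)-2,5-dimethyl-1-(2-methylprop-2-en-1-yl)thiolan-1-ium bromide F1. F1 and 1 with NaOH in tBuOH/H2O at rt give, through the ylide, the trans vinyl epoxide 1-{4-hydroxy-3-[(2S,3S)-3-(prop-1-en-2-yl)oxiran-2-yl]phenyl}ethan-1-one F2. In the same pot the neighbouring phenoxide opens the allylic epoxide carbon of F2 with inversion, which gives the trans alcohol 5. If the sulfide induces the opposite sense, the (2S,5S)-sulfide is used.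

**Second: step 6.** The hindered secondary benzylic alcohol may capture the acylpalladium slowly. Zerovalent palladium could also ionise the allylic acetate or the allylic aryl ether, and the vinylpalladium stage could lose acetate.

The fallback sets out from 9 (with 5) and comes back at 11. It separates carbonylation from ester formation so that palladium never meets 5. Hydroxycarbonylation of 9 (Pd(OAc)2, dppf, CO 1 atm, KOAc, DMF/H2O, 50 °C) gives (2Z)-2-[(acetyloxy)methyl]but-2-enoic acid F3. F3 with 2,4,6-trichlorobenzoyl chloride and Et3N in toluene gives the mixed anhydride (2Z)-2-[(acetyloxy)methyl]but-2-enoic 2,4,6-trichlorobenzoic anhydride F4. F4 acylates 5 (DMAP, toluene, 0 °C to rt) to give 11 with retention at C3.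

**Third: step 3.** The iodoenal 7 is sensitive, and the iodination can stall or give polymeric material.

The fallback sets out from 6 and comes back at 8. It introduces the halogen by addition–elimination. Br2 in CH2Cl2 at −20 °C adds to 6 to give rac-(2R,3S)-2,3-dibromobutanal F5. Et3N removes HBr (E1cB) to give the thermodynamic (Z)-2-bromobut-2-enal F6. NaBH4 in MeOH at 0 °C gives (Z)-2-bromobut-2-en-1-ol F7. Copper-catalysed halide exchange with retention (CuI, trans-N,N'-dimethylcyclohexane-1,2-diamine, NaI, dioxane, 110 °C) converts F7 into 8.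

## Further compounds

F1 | step 2 | (2R,5R)-2,5-dimethyl-1-(2-methylprop-2-en-1-yl)thiolan-1-ium bromide | C[C@@H]1CC[C@@H](C)[S+]1CC(C)=C.[Br-]
F2 | step 2 | 1-{4-hydroxy-3-[(2S,3S)-3-(prop-1-en-2-yl)oxiran-2-yl]phenyl}ethan-1-one | C=C(C)[C@@H]1O[C@H]1c1cc(C(C)=O)ccc1O
F3 | step 6 | (2Z)-2-[(acetyloxy)methyl]but-2-enoic acid | C/C=C(/COC(C)=O)C(=O)O
F4 | step 6 | (2Z)-2-[(acetyloxy)methyl]but-2-enoic 2,4,6-trichlorobenzoic anhydride | C/C=C(/COC(C)=O)C(=O)OC(=O)c1c(Cl)cc(Cl)cc1Cl
F5 | step 3 | rac-(2R,3S)-2,3-dibromobutanal | C[C@H](Br)[C@H](Br)C=O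
F6 | step 3 | (Z)-2-bromobut-2-enal | C/C=C(\Br)C=O
F7 | step 3 | (Z)-2-bromobut-2-en-1-ol | C/C=C(\Br)CO
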